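**Retrosynthetic overview**
1. Target 22 ⇐ 21 by one BCl3 step that cleaves the O‑benzyl and the carbonyl‑chelated O‑ethyl group and leaves the naphthyl OMe.
2. 21 ⇐ furyl alkoxy‑ynone 19 by an intramolecular furan Diels–Alder/aromatisation that closes the cyclohexanone ring and builds the catechol ring in the same operation (furan O → C7–OH, ynone OEt → C8–O).
3. 19 ⇐ Weinreb amide 16 + lithium ethoxyacetylide; 16 ⇐ acid 14.
4. 14 (C4 = S) ⇐ (R)‑lactone 10 + 2‑furylzinc by a stereoinvertive Ni‑catalysed C(sp3)–C(sp2) coupling; 10 ⇐ keto acid 8 by asymmetric transfer hydrogenation.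
5. 8 ⇐ succinic anhydride + the aryllithium from 5‑methoxy‑1‑naphthol (para‑bromination, O‑benzylation). Ring order: naphthalene bought, then both tetralone rings together.

Assumption: 5‑methoxynaphthalen‑1‑ol is bought (it is also one methylation from 1,5‑dihydroxynaphthalene), and the catalyst enantiomer in step 4 is assigned by analogy with acetophenone‑type ketones.

**Step 1**
Reactants: 1 5-methoxynaphthalen-1-ol; 2 N-bromosuccinimide
Product: 3 4-bromo-5-methoxynaphthalen-1-ol
Conditions: NBS (1.0 equiv), MeCN, −20 → 0 °C, dark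
Reagents that add atoms: N-bromosuccinimide (2), O=C1CCC(=O)N1Br
Why: Electrophilic aromatic bromination (SEAr) of a 1‑naphthol goes para to the free OH, which activates its ring more than OMe does; this is the same peri‑to‑OMe position at which 1,5‑dimethoxynaphthalene brominates.

**Step 2**
Reactants: 3 4-bromo-5-methoxynaphthalen-1-ol; 4 benzyl bromide
Product: 5 1-(benzyloxy)-4-bromo-5-methoxynaphthalene
Conditions: BnBr, K2CO3, DMF, rt
Reagents that add atoms: benzyl bromide (4), BrCc1ccccc1
Why: Williamson ether synthesis on the naphthoxide; the benzyl ether survives organolithium, Ni(0) and Lewis‑acid steps and blocks quinone‑methide formation at the later benzylic centre.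

**Step 3**
Reactants: 5 1-(benzyloxy)-4-bromo-5-methoxynaphthalene; 6 succinic anhydride
Product: 8 4-[4-(benzyloxy)-8-methoxynaphthalen-1-yl]-4-oxobutanoic acid, via aryllithium 7 (not isolated)
Conditions: n-BuLi, THF, −78 °C; then add to succinic anhydride, THF, −78 °C → rt; 1 M HCl
Reagents that add atoms: succinic anhydride (6), O=C1CCC(=O)O1
Why: Bromine–lithium exchange followed by acylative ring‑opening of the cyclic anhydride; the carboxylate formed and the peri‑OMe hindrance of the new ketone stop a second addition.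

**Step 4**
Reactants: 8 4-[4-(benzyloxy)-8-methoxynaphthalen-1-yl]-4-oxobutanoic acid
Product: 10 (5R)-5-[4-(benzyloxy)-8-methoxynaphthalen-1-yl]oxolan-2-one, via hydroxy acid 9 (not isolated)
Conditions: RuCl[(R,R)-TsDPEN](p-cymene) (2 mol%), HCO2H–Et3N (5:2), DMF, 40 °C; lactonises on concentration (no strong acid)
Reagents that add atoms: none
Why: Noyori asymmetric transfer hydrogenation of the aryl ketone; the (R,R) catalyst delivers hydride to the face that gives the (R) carbinol (aryl versus CH2 differentiation as for acetophenone), and the γ‑hydroxy acid closes to the lactone without touching the new centre.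

**Step 5**
Reactants: 10 (5R)-5-[4-(benzyloxy)-8-methoxynaphthalen-1-yl]oxolan-2-one; 11 furan
Product: 14 (4S)-4-[4-(benzyloxy)-8-methoxynaphthalen-1-yl]-4-(furan-2-yl)butanoic acid, via furan-2-yllithium 12 (not isolated), via furan-2-ylzinc chloride 13 (not isolated)
Conditions: furan, n-BuLi, THF, 0 °C; ZnCl2; then 10, Ni(cod)2 (10 mol%), DPEphos (12 mol%), PhMe–THF, rt; 1 M HCl
Reagents that add atoms: furan (11), c1ccoc1
Why: Proposed new method: stereospecific Ni‑catalysed Negishi ring‑opening of the benzylic lactone, in which Ni(0) attacks the naphthylic C–O bond from the back (SN2‑type oxidative addition, inversion), the nickel carboxylate transmetalates with the furylzinc and reductive elimination proceeds with retention, so (R)‑10 gives (S)‑14; the closest known reaction type is the stereospecific nickel‑catalysed ring‑opening cross‑coupling of enantioenriched aryl‑substituted lactones with dimethylzinc and of benzylic ethers with aryl Grignard reagents, both with inversion.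

**Step 6**
Reactants: 14 (4S)-4-[4-(benzyloxy)-8-methoxynaphthalen-1-yl]-4-(furan-2-yl)butanoic acid; 15 N,O-dimethylhydroxylamine hydrochloride
Product: 16 (4S)-4-[4-(benzyloxy)-8-methoxynaphthalen-1-yl]-4-(furan-2-yl)-N-methoxy-N-methylbutanamide
Conditions: MeNHOMe·HCl, EDC·HCl, HOBt (cat.), N-methylmorpholine, CH2Cl2, 0 °C → rt
Reagents that add atoms: N,O-dimethylhydroxylamine hydrochloride (15), CNOC.Cl
Why: Carbodiimide amide coupling to the Weinreb amide under neutral conditions that leave the furan and the remote stereocentre untouched.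

**Step 7**
Reactants: 16 (4S)-4-[4-(benzyloxy)-8-methoxynaphthalen-1-yl]-4-(furan-2-yl)-N-methoxy-N-methylbutanamide; 17 ethoxyacetylene
Product: 19 (6S)-6-[4-(benzyloxy)-8-methoxynaphthalen-1-yl]-1-ethoxy-6-(furan-2-yl)hex-1-yn-3-one, via lithium ethoxyacetylide 18 (not isolated)
Conditions: ethoxyacetylene, n-BuLi, THF, −78 °C; then 16, −78 → −30 °C; sat. NH4Cl, cold
Reagents that add atoms: ethoxyacetylene (17), CCOC#C
Why: Weinreb ketone synthesis; the chelated tetrahedral intermediate holds until the quench, so the sensitive push–pull ynone never meets excess acetylide.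

**Step 8**
Reactants: 19 (6S)-6-[4-(benzyloxy)-8-methoxynaphthalen-1-yl]-1-ethoxy-6-(furan-2-yl)hex-1-yn-3-one
Product: 21 (4S)-4-[4-(benzyloxy)-8-methoxynaphthalen-1-yl]-8-ethoxy-7-hydroxy-3,4-dihydronaphthalen-1(2H)-one, via oxa-bridged cycloadduct 20 (not isolated)
Conditions: Me2AlCl (2.2 equiv), CH2Cl2 (0.01 M), −78 → −20 °C; 1 M HCl
Reagents that add atoms: none
Why: Proposed new method: intramolecular Diels–Alder of the furan (IMDAF) with the tethered alkoxy‑ynone followed by in‑flask opening of the oxygen bridge; the four‑atom tether forces furan C2 onto the ynone α‑carbon (cyclohexanone ring closes) while the nucleophilic furan C5 adds to the Lewis‑acid‑activated, ethoxy‑bearing β‑carbon (six‑membered carbocycle closes), and the 7‑oxanorbornadiene 20 then ionises at the quaternary bridgehead (cation stabilised by OEt as a vinylogous oxocarbenium) and aromatises by 1,2‑H shift/tautomerisation, so the furan oxygen becomes the C7 phenol and the ethoxy carbon becomes C8; C4 is not involved and stays S; the closest known reaction type is the alkylaluminium‑chloride‑promoted IMDAF of 2‑alkylfurans with tethered enones and the IMDAF/aromatisation of furan–ynones to annulated phenols.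

**Step 9**
Reactants: 21 (4S)-4-[4-(benzyloxy)-8-methoxynaphthalen-1-yl]-8-ethoxy-7-hydroxy-3,4-dihydronaphthalen-1(2H)-one
Product: 22 (4S)-7,8-dihydroxy-4-(4-hydroxy-8-methoxynaphthalen-1-yl)-3,4-dihydronaphthalen-1(2H)-one
Conditions: BCl3 (6 equiv), pentamethylbenzene (3 equiv), CH2Cl2, −78 → 0 °C; MeOH quench
Reagents that add atoms: none
Why: BCl3 ether cleavage: the C8 ethyl ether is removed by carbonyl/neighbouring‑borate chelation and the benzyl ether by ionisation with the benzyl cation trapped by pentamethylbenzene (Friedel–Crafts scavenging), while the non‑chelated naphthyl methyl ether is not attacked at this temperature; the stereocentre is not touched.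

**Compound list**
1 | 5-methoxynaphthalen-1-ol | COc1cccc2c(O)cccc12 | starting material
2 | N-bromosuccinimide | O=C1CCC(=O)N1Br | starting material
3 | 4-bromo-5-methoxynaphthalen-1-ol | COc1cccc2c(O)ccc(Br)c12 | intermediate
4 | benzyl bromide | BrCc1ccccc1 | starting material
5 | 1-(benzyloxy)-4-bromo-5-methoxynaphthalene | COc1cccc2c(OCc3ccccc3)ccc(Br)c12 | intermediate
6 | succinic anhydride | O=C1CCC(=O)O1 | starting material
7 | [4-(benzyloxy)-8-methoxynaphthalen-1-yl]lithium (not isolated) | [Li]c1ccc(OCc2ccccc2)c2cccc(OC)c12 | intermediate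
8 | 4-[4-(benzyloxy)-8-methoxynaphthalen-1-yl]-4-oxobutanoic acid | OC(=O)CCC(=O)c1ccc(OCc2ccccc2)c2cccc(OC)c12 | intermediate
9 | (4R)-4-[4-(benzyloxy)-8-methoxynaphthalen-1-yl]-4-hydroxybutanoic acid (not isolated) | OC(=O)CC[C@@H](O)c1ccc(OCc2ccccc2)c2cccc(OC)c12 | intermediate
10 | (5R)-5-[4-(benzyloxy)-8-methoxynaphthalen-1-yl]oxolan-2-one | O=C1CC[C@H](c2ccc(OCc3ccccc3)c3cccc(OC)c23)O1 | intermediate
11 | furan | c1ccoc1 | starting material
12 | furan-2-yllithium (not isolated) | [Li]c1ccco1 | intermediate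
13 | furan-2-ylzinc chloride (not isolated) | Cl[Zn]c1ccco1 | intermediate
14 | (4S)-4-[4-(benzyloxy)-8-methoxynaphthalen-1-yl]-4-(furan-2-yl)butanoic acid | OC(=O)CC[C@H](c1ccco1)c1ccc(OCc2ccccc2)c2cccc(OC)c12 | intermediate
15 | N,O-dimethylhydroxylamine hydrochloride | CNOC.Cl | starting material
16 | (4S)-4-[4-(benzyloxy)-8-methoxynaphthalen-1-yl]-4-(furan-2-yl)-N-methoxy-N-methylbutanamide | CON(C)C(=O)CC[C@H](c1ccco1)c1ccc(OCc2ccccc2)c2cccc(OC)c12 | intermediate
17 | ethoxyacetylene | CCOC#C | starting material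
18 | lithium ethoxyacetylide (not isolated) | [Li]C#COCC | intermediate
19 | (6S)-6-[4-(benzyloxy)-8-methoxynaphthalen-1-yl]-1-ethoxy-6-(furan-2-yl)hex-1-yn-3-one | CCOC#CC(=O)CC[C@H](c1ccco1)c1ccc(OCc2ccccc2)c2cccc(OC)c12 | intermediate
20 | IMDAF adduct of 19: 7-oxabicyclo[2.2.1]hepta-2,5-diene fused to the new cyclohexanone ring, C4 as in 19, both bridgehead epimers (not isolated) | CCOC1=C2C(=O)CC[C@@H](c5ccc(OCc6ccccc6)c6cccc(OC)c56)C23OC1C=C3 | intermediate
21 | (4S)-4-[4-(benzyloxy)-8-methoxynaphthalen-1-yl]-8-ethoxy-7-hydroxy-3,4-dihydronaphthalen-1(2H)-one | CCOc1c(O)ccc2c1C(=O)CC[C@H]2c1ccc(OCc3ccccc3)c3cccc(OC)c13 | intermediate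
22 | (4S)-7,8-dihydroxy-4-(4-hydroxy-8-methoxynaphthalen-1-yl)-3,4-dihydronaphthalen-1(2H)-one | COc1cccc2c(O)ccc([C@@H]3CCC(=O)c4c3ccc(O)c4O)c12 | target

**Step count**
Total: 9 steps. Longest linear sequence: 9 steps (1 → 22).

**Three steps most likely to fail, with fallbacks**

Step 8 (alkoxy‑ynone IMDAF/aromatisation). The push–pull ynone may add chloride or methyl, or polymerise the furan, faster than it cyclises. The fallback sets out from 16 and comes back at 22; it keeps the furan benzannulation but brings in the C8 oxygen afterwards. Add ethynylmagnesium bromide to 16 to give the terminal ynone (6S)-6-[4-(benzyloxy)-8-methoxynaphthalen-1-yl]-6-(furan-2-yl)hex-1-yn-3-one F1. Brominate the alkyne terminus (NBS, cat. AgNO3, acetone) to the bromo‑ynone (6S)-6-[4-(benzyloxy)-8-methoxynaphthalen-1-yl]-1-bromo-6-(furan-2-yl)hex-1-yn-3-one F2. Heat F2 (PhMe, 110 °C) so that the same intramolecular furan cycloaddition and bridge opening give (4S)-4-[4-(benzyloxy)-8-methoxynaphthalen-1-yl]-8-bromo-7-hydroxy-3,4-dihydronaphthalen-1(2H)-one F3. Replace bromide by hydroxide under copper catalysis (CuI, 8‑hydroxyquinoline, KOH, DMSO–H2O, 100 °C, argon) to obtain (4S)-4-[4-(benzyloxy)-8-methoxynaphthalen-1-yl]-7,8-dihydroxy-3,4-dihydronaphthalen-1(2H)-one F4. Debenzylate F4 with BCl3/pentamethylbenzene to reach 22.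

Step 5 (stereoinvertive Ni coupling of the lactone). The electron‑rich naphthylic C–O bond may ionise (loss of ee), β‑hydride elimination may compete, or the furylzinc may fail to transmetalate. The fallback sets out from 5 and comes back at 16; it sets the stereocentre by conjugate addition instead of substitution.
- Convert 5 (n‑BuLi, B(OiPr)3, then aqueous acid) into [4-(benzyloxy)-8-methoxynaphthalen-1-yl]boronic acid F5.
- Add F5 to methyl (E)-3-(furan-2-yl)acrylate under Rh(I)/chiral diene or BINAP catalysis (Hayashi–Miyaura 1,4‑addition, ligand enantiomer chosen to give S) to form methyl (3S)-3-[4-(benzyloxy)-8-methoxynaphthalen-1-yl]-3-(furan-2-yl)propanoate F6.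
- Saponify (LiOH) to (3S)-3-[4-(benzyloxy)-8-methoxynaphthalen-1-yl]-3-(furan-2-yl)propanoic acid F7.
- Homologate by Arndt–Eistert: mixed anhydride then TMSCHN2 gives (4S)-4-[4-(benzyloxy)-8-methoxynaphthalen-1-yl]-1-diazo-4-(furan-2-yl)butan-2-one F8, and Wolff rearrangement (AgOBz, Et3N) in the presence of MeNHOMe gives 16 directly.

Step 7 (alkoxy‑ynone by acyl substitution). The ynone may not survive the basic addition and quench. The fallback sets out from 16 and comes back at 19; it uses carbonyl addition and a neutral oxidation. Reduce 16 with DIBAL‑H (−78 °C) to (4S)-4-[4-(benzyloxy)-8-methoxynaphthalen-1-yl]-4-(furan-2-yl)butanal F9. Add lithium ethoxyacetylide to obtain (6S)-6-[4-(benzyloxy)-8-methoxynaphthalen-1-yl]-1-ethoxy-6-(furan-2-yl)hex-1-yn-3-ol F10 as a mixture of C3 epimers. Oxidise F10 with activated MnO2 (CH2Cl2, rt) to 19.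

**Further compounds**
F1 | step 8 | (6S)-6-[4-(benzyloxy)-8-methoxynaphthalen-1-yl]-6-(furan-2-yl)hex-1-yn-3-one | C#CC(=O)CC[C@H](c1ccco1)c1ccc(OCc2ccccc2)c2cccc(OC)c12
F2 | step 8 | (6S)-6-[4-(benzyloxy)-8-methoxynaphthalen-1-yl]-1-bromo-6-(furan-2-yl)hex-1-yn-3-one | BrC#CC(=O)CC[C@H](c1ccco1)c1ccc(OCc2ccccc2)c2cccc(OC)c12
F3 | step 8 | (4S)-4-[4-(benzyloxy)-8-methoxynaphthalen-1-yl]-8-bromo-7-hydroxy-3,4-dihydronaphthalen-1(2H)-one | Oc1ccc2c(c1Br)C(=O)CC[C@H]2c1ccc(OCc3ccccc3)c3cccc(OC)c13
F4 | step 8 | (4S)-4-[4-(benzyloxy)-8-methoxynaphthalen-1-yl]-7,8-dihydroxy-3,4-dihydronaphthalen-1(2H)-one | Oc1ccc2c(c1O)C(=O)CC[C@H]2c1ccc(OCc3ccccc3)c3cccc(OC)c13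
F5 | step 5 | [4-(benzyloxy)-8-methoxynaphthalen-1-yl]boronic acid | OB(O)c1ccc(OCc2ccccc2)c2cccc(OC)c12
F6 | step 5 | methyl (3S)-3-[4-(benzyloxy)-8-methoxynaphthalen-1-yl]-3-(furan-2-yl)propanoate | COC(=O)C[C@H](c1ccco1)c1ccc(OCc2ccccc2)c2cccc(OC)c12
F7 | step 5 | (3S)-3-[4-(benzyloxy)-8-methoxynaphthalen-1-yl]-3-(furan-2-yl)propanoic acid | OC(=O)C[C@H](c1ccco1)c1ccc(OCc2ccccc2)c2cccc(OC)c12
F8 | step 5 | (4S)-4-[4-(benzyloxy)-8-methoxynaphthalen-1-yl]-1-diazo-4-(furan-2-yl)butan-2-one | [N-]=[N+]=CC(=O)C[C@H](c1ccco1)c1ccc(OCc2ccccc2)c2cccc(OC)c12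
F9 | step 7 | (4S)-4-[4-(benzyloxy)-8-methoxynaphthalen-1-yl]-4-(furan-2-yl)butanal | O=CCC[C@H](c1ccco1)c1ccc(OCc2ccccc2)c2cccc(OC)c12
F10 | step 7 | (6S)-6-[4-(benzyloxy)-8-methoxynaphthalen-1-yl]-1-ethoxy-6-(furan-2-yl)hex-1-yn-3-ol | CCOC#CC(O)CC[C@H](c1ccco1)c1ccc(OCc2ccccc2)c2cccc(OC)c12
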